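**Plan**

1. Retrosynthesis: after removal of the TIPS ether, the acetonide and the lactone mask, the side chain is cut at C3'–C4' (methyl-bearing alkene carbon to the next CH2) and, in the same way, at C7'–C8'; the arene goes back to 4,6-dihydroxyphthalide.
2. Enabling feature: the phenol oxygen on C4 is ortho to the side chain on C5, so O4, aromatic C4 and C5, C1', C2' and C3' can be closed to a six-membered 4H-pyran ring (a 4H-chromene) in which O and C1' are locked cis across C2'=C3'.
3. Forward, arene: phthalide formation, O6 silylation, O4 allylation, Claisen shift to C5, O-vinylation and ring-closing metathesis build that chromene; the lactone is then lowered to an aldehyde aminal with a free CH2OH.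
4. Forward, chain: the C8'–C12' iodide from (S)-α-hydroxy-γ-butyrolactone is joined to lithiated 2,3-dihydrofuran by a cuprate 1,2-metallate rearrangement with methylation (C4'–C7', 6'E) and converted to the iodide.
5. Key event: the cuprate from this iodide and the C2-lithiated chromene undergoes the same 1,2-shift, which makes C3'–C4', opens the pyran ring to the free C4 phenol and leaves an alkenylcopper that iodomethane methylates (2'E); hydrolysis, lactol oxidation and desilylation finish.
6. Stereochemistry: C10' (S) comes unchanged from the lactone; both E alkenes come from the invertive 1,2-shift on a cyclic enol ether followed by retentive methylation.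

Key step: step 15

Remark: ring positions are those of phthalide (isobenzofuran-1(3H)-one) and primed numbers count the side chain from the ring; 3,5-dimethoxybenzoic acid, (S)-3-hydroxydihydrofuran-2(3H)-one and 2,3-dihydrofuran are taken as commercial.

**Arene fragment**

Step 1
Reactants: 1 3,5-dimethoxybenzoic acid
Product: 3 4,6-dimethoxyphthalide, via 2-(hydroxymethyl)-3,5-dimethoxybenzoic acid 2 (not isolated)
Conditions: 37% aq. HCHO, conc. HCl, AcOH, 90 °C
Reagents that add atoms: formaldehyde (C=O)
Why: Blanc-type hydroxymethylation should occur at C2, ortho to the carboxyl group and ortho/para to the two methoxy groups, and the benzylic alcohol lactonises under the acid.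

Step 2
Reactants: 3 4,6-dimethoxyphthalide
Product: 4 4,6-dihydroxyphthalide
Conditions: BBr3 (3 equiv), CH2Cl2, −78 °C to rt; H2O
Reagents that add atoms: none
Why: Lewis-acid ether cleavage, in which bromide removes each O-methyl group from the boron-complexed ether; any opened lactone recloses on aqueous work-up.

Step 3
Reactants: 4 4,6-dihydroxyphthalide
Product: 5 4-hydroxy-6-[(triisopropylsilyl)oxy]phthalide
Conditions: TIPSCl (1.05 equiv), imidazole, DMF, 0 °C
Reagents that add atoms: triisopropylsilyl chloride (CC(C)[Si](Cl)(C(C)C)C(C)C)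
Why: Silylation with a bulky chlorosilane should select the C6 hydroxyl, which has two ortho hydrogens, over the C4 hydroxyl, which is ortho to the lactone CH2.

Step 4
Reactants: 5 4-hydroxy-6-[(triisopropylsilyl)oxy]phthalide
Product: 6 4-(allyloxy)-6-[(triisopropylsilyl)oxy]phthalide
Conditions: allyl bromide, K2CO3, acetone, 50 °C
Reagents that add atoms: allyl bromide (C=CCBr)
Why: Williamson etherification of the remaining phenol; the aryl TIPS ether should be stable to carbonate in acetone.

Step 5
Reactants: 6 4-(allyloxy)-6-[(triisopropylsilyl)oxy]phthalide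
Product: 8 5-allyl-4-hydroxy-6-[(triisopropylsilyl)oxy]phthalide, via ortho-dienone 7 (not isolated)
Conditions: PhNEt2, 190 °C, sealed tube
Reagents that add atoms: none
Why: Aromatic Claisen rearrangement, a [3,3] shift that can only reach C5 because the other ortho position (C3a) is the ring fusion, followed by tautomerisation of dienone 7.

Step 6
Reactants: 8 5-allyl-4-hydroxy-6-[(triisopropylsilyl)oxy]phthalide
Product: 9 5-allyl-6-[(triisopropylsilyl)oxy]-4-(vinyloxy)phthalide
Conditions: Cu(OAc)2 (1 equiv), 2,4,6-trivinylcyclotriboroxane·pyridine (0.7 equiv), pyridine, CH2Cl2, air, rt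
Reagents that add atoms: 2,4,6-trivinylcyclotriboroxane–pyridine complex (C=CB1OB(C=C)OB(C=C)O1.c1ccncc1)
Why: Chan–Lam-type copper-mediated O-vinylation of a phenol under non-basic conditions that should spare the lactone and the silyl ether.

Step 7
Reactants: 9 5-allyl-6-[(triisopropylsilyl)oxy]-4-(vinyloxy)phthalide
Product: 10 lactone of 8-(hydroxymethyl)-5-[(triisopropylsilyl)oxy]-4H-chromene-7-carboxylic acid
Conditions: second-generation Grubbs catalyst RuCl2(=CHPh)(H2IMes)(PCy3) (5 mol%), 1,4-benzoquinone (10 mol%), toluene, 60 °C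
Reagents that add atoms: none
Why: Ring-closing metathesis between the allyl group and the aryl vinyl ether gives the six-membered cyclic enol ether (4H-chromene) with loss of ethene; benzoquinone suppresses allyl isomerisation.

Step 8
Reactants: 10 lactone of 8-(hydroxymethyl)-5-[(triisopropylsilyl)oxy]-4H-chromene-7-carboxylic acid
Product: 11 cyclic hemiacetal (lactol) of 8-(hydroxymethyl)-5-[(triisopropylsilyl)oxy]-4H-chromene-7-carbaldehyde
Conditions: DIBAL-H (i-Bu2AlH, 1.2 equiv), CH2Cl2, −78 °C; aq. Rochelle salt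
Reagents that add atoms: none
Why: Partial hydride reduction of the lactone stops at the aluminium hemiacetal at low temperature and leaves the enol ether and silyl ether untouched.

Step 9
Reactants: 11 cyclic hemiacetal (lactol) of 8-(hydroxymethyl)-5-[(triisopropylsilyl)oxy]-4H-chromene-7-carbaldehyde
Product: 12 {7-(1,3-diphenylimidazolidin-2-yl)-5-[(triisopropylsilyl)oxy]-4H-chromen-8-yl}methanol
Conditions: N,N'-diphenylethane-1,2-diamine (1.1 equiv), 4 Å molecular sieves, MeOH–CH2Cl2, rt
Reagents that add atoms: N,N'-diphenylethane-1,2-diamine (C(CNc1ccccc1)Nc1ccccc1)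
Why: Aminal formation from the open hydroxy-aldehyde tautomer, as with aldoses and this diamine, runs without acid and so spares the enol ether; it masks the carbonyl as a weakly basic imidazolidine and leaves the CH2OH free, so the later lithiation meets no benzylic ether C–H and no leaving group.

**Side-chain fragment**

Step 10
Reactants: 13 (S)-3-hydroxydihydrofuran-2(3H)-one
Product: 14 (3S)-4-methylpentane-1,3,4-triol
Conditions: MeMgBr (3.5 equiv), THF, 0 °C to rt; aq. NH4Cl
Reagents that add atoms: methylmagnesium bromide (C[Mg]Br)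
Why: Double Grignard addition to the lactone carbonyl gives the tertiary alcohol; the α-stereocentre is carried as its magnesium alkoxide, which suppresses enolisation, so the (S) configuration is kept.

Step 11
Reactants: 14 (3S)-4-methylpentane-1,3,4-triol
Product: 15 2-[(4S)-2,2,5,5-tetramethyl-1,3-dioxolan-4-yl]ethan-1-ol
Conditions: Me2C(OMe)2, TsOH (cat.), acetone, rt
Reagents that add atoms: 2,2-dimethoxypropane (COC(C)(C)OC)
Why: Acid-catalysed ketalisation under equilibrating conditions should favour the five-membered dioxolane on the vicinal diol over the six-membered dioxane, which would carry an axial methyl group.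

Step 12
Reactants: 15 2-[(4S)-2,2,5,5-tetramethyl-1,3-dioxolan-4-yl]ethan-1-ol
Product: 16 (4S)-4-(2-iodoethyl)-2,2,5,5-tetramethyl-1,3-dioxolane
Conditions: PPh3, imidazole, iodine, CH2Cl2, 0 °C to rt
Reagents that add atoms: iodine (II)
Why: Appel-type iodination of the primary alcohol through its alkoxyphosphonium salt; imidazole keeps the medium non-acidic for the acetonide.

Step 13
Reactants: 16 (4S)-4-(2-iodoethyl)-2,2,5,5-tetramethyl-1,3-dioxolane; 17 2,3-dihydrofuran
Product: 22 (3E)-4-methyl-6-[(4S)-2,2,5,5-tetramethyl-1,3-dioxolan-4-yl]hex-3-en-1-ol, via alkyllithium 18 (not isolated), via 5-lithio-2,3-dihydrofuran 19 (not isolated), via mixed cuprate 20 (not isolated), via alkenylcopper alkoxide 21 (not isolated)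
Conditions: 16, t-BuLi (2 equiv), Et2O, −78 °C; CuBr·SMe2 (1 equiv), Me2S, −78 to −40 °C; add 19 (from 17, t-BuLi, THF, −78 to 0 °C) at −78 °C, warm to rt; MeI, 0 °C to rt; aq. NH4Cl/NH3
Reagents that add atoms: iodomethane (CI)
Why: Known 1,2-metallate rearrangement of an α-alkoxyalkenyl cuprate: the alkyl group of 20 shifts from copper to the lithiated enol ether carbon with inversion as the ring C–O bond breaks, and iodomethane alkylates alkenylcopper 21 with retention, so the methyl ends cis and the new chain trans to the CH2CH2OH arm (6'E); the C10' stereocentre is not involved.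

Step 14
Reactants: 22 (3E)-4-methyl-6-[(4S)-2,2,5,5-tetramethyl-1,3-dioxolan-4-yl]hex-3-en-1-ol
Product: 23 (4S)-4-[(3E)-6-iodo-3-methylhex-3-en-1-yl]-2,2,5,5-tetramethyl-1,3-dioxolane
Conditions: PPh3, imidazole, iodine, CH2Cl2, 0 °C to rt
Reagents that add atoms: iodine (II)
Why: Appel-type iodination of the homoallylic primary alcohol, which leaves the alkene geometry and the acetonide untouched.

**Fragment union and endgame**

Step 15
Reactants: 23 (4S)-4-[(3E)-6-iodo-3-methylhex-3-en-1-yl]-2,2,5,5-tetramethyl-1,3-dioxolane; 12 {7-(1,3-diphenylimidazolidin-2-yl)-5-[(triisopropylsilyl)oxy]-4H-chromen-8-yl}methanol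
Product: 28 [2-(1,3-diphenylimidazolidin-2-yl)-6-hydroxy-5-{(2E,6E)-3,7-dimethyl-9-[(4S)-2,2,5,5-tetramethyl-1,3-dioxolan-4-yl]nona-2,6-dien-1-yl}-4-[(triisopropylsilyl)oxy]phenyl]methanol, via homoallyllithium 24 (not isolated), via dilithiated chromene 25 (not isolated), via mixed cuprate 26 (not isolated), via alkenylcopper aryloxide 27 (not isolated)
Conditions: 23, t-BuLi (2 equiv), Et2O, −78 °C; CuBr·SMe2 (1 equiv), Me2S, −78 to −40 °C; add 25 (from 12, t-BuLi (2.1 equiv), THF, −78 °C) at −78 °C, warm to 0 °C; MeI (5 equiv), −30 °C to rt; aq. NH4Cl/NH3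
Reagents that add atoms: iodomethane (CI)
Why: Proposed new method: after the hydroxyl proton, t-BuLi should remove the vinylic C2–H next to the ring oxygen of 12 (the neighbouring lithium alkoxide can hold the base beside that oxygen), and union with the alkylcopper from 24 should give ate complex 26, in which the alkyl group shifts from copper to C2 in the plane of the double bond while the C2–O bond breaks and a lithium aryloxide, a better leaving group than the alkoxide of the known cases, departs; the closest known reaction type is the 1,2-metallate rearrangement of α-lithiated 2,3-dihydrofurans and 3,4-dihydro-2H-pyrans with organocuprates followed by alkylation of the alkenylcopper, as used in step 13. No ring is closed: the pyran ring, a temporary tether, is opened and releases the C4 phenol of the target. No stereocentre is formed, but the geometry of the new trisubstituted alkene is fixed by the ring, because O and the benzylic CH2 are held cis on the enol ether, the shift inverts the carbenoid carbon so that the incoming chain ends trans to the benzylic CH2 and copper cis to it, and iodomethane then replaces copper with retention to give the 2'E alkene. The step needs metalation at C2 and not at the benzylic-allylic C4 or another benzylic position, and methylation at carbon and not at oxygen: the masked aldehyde is an N-aryl aminal and the neighbouring CH2OH is carried as its alkoxide, the aryl silyl ether is bulky and a poor director of lithiation, and lithium alkoxides and aryloxides should be inert to iodomethane in ethereal solvent at this temperature. The C10' stereocentre of 23 is remote and untouched.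

Step 16
Reactants: 28 [2-(1,3-diphenylimidazolidin-2-yl)-6-hydroxy-5-{(2E,6E)-3,7-dimethyl-9-[(4S)-2,2,5,5-tetramethyl-1,3-dioxolan-4-yl]nona-2,6-dien-1-yl}-4-[(triisopropylsilyl)oxy]phenyl]methanol
Product: 29 5-[(2E,6E,10S)-10,11-dihydroxy-3,7,11-trimethyldodeca-2,6-dien-1-yl]-6-[(triisopropylsilyl)oxy]-1,3-dihydroisobenzofuran-1,4-diol (both epimers at the hemiacetal carbon)
Conditions: 1 M aq. HCl, THF, 0 °C to rt
Reagents that add atoms: water (O)
Why: Acid hydrolysis cleaves the aminal and the acetonide in one operation, and the freed aldehyde is captured by the neighbouring CH2OH as the lactol; dilute acid at room temperature should not cyclise the ortho-prenyl phenol, and the C10' configuration is unaffected.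

Step 17
Reactants: 29 5-[(2E,6E,10S)-10,11-dihydroxy-3,7,11-trimethyldodeca-2,6-dien-1-yl]-6-[(triisopropylsilyl)oxy]-1,3-dihydroisobenzofuran-1,4-diol
Product: 30 4-hydroxy-5-[(2E,6E,10S)-10,11-dihydroxy-3,7,11-trimethyldodeca-2,6-dien-1-yl]-6-[(triisopropylsilyl)oxy]isobenzofuran-1(3H)-one
Conditions: activated MnO2 (15 equiv), CH2Cl2, rt
Reagents that add atoms: none
Why: MnO2 oxidation of the benzylic lactol to the phthalide; the saturated secondary and tertiary alcohols and the alkenes are not substrates for this oxidant.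

Step 18
Reactants: 30 4-hydroxy-5-[(2E,6E,10S)-10,11-dihydroxy-3,7,11-trimethyldodeca-2,6-dien-1-yl]-6-[(triisopropylsilyl)oxy]isobenzofuran-1(3H)-one
Product: 31 target
Conditions: Bu4NF, AcOH (1:1), THF, 0 °C
Reagents that add atoms: none
Why: Fluoride-induced cleavage of the aryl silyl ether, buffered with acetic acid so that the lactone and the prenylated resorcinol are not exposed to free phenoxide base.

**Compound list**

1 | 3,5-dimethoxybenzoic acid | COc1cc(OC)cc(C(=O)O)c1 | starting material
2 | 2-(hydroxymethyl)-3,5-dimethoxybenzoic acid | COc1cc(OC)c(CO)c(C(=O)O)c1 | intermediate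
3 | 4,6-dimethoxyphthalide | COc1cc(OC)c2COC(=O)c2c1 | intermediate
4 | 4,6-dihydroxyphthalide | Oc1cc(O)c2COC(=O)c2c1 | intermediate
5 | 4-hydroxy-6-[(triisopropylsilyl)oxy]phthalide | CC(C)[Si](Oc1cc(O)c2COC(=O)c2c1)(C(C)C)C(C)C | intermediate
6 | 4-(allyloxy)-6-[(triisopropylsilyl)oxy]phthalide | CC(C)[Si](Oc1cc(OCC=C)c2COC(=O)c2c1)(C(C)C)C(C)C | intermediate
7 | ortho-dienone (4-oxo tautomer of 8 with allyl and H on sp3 C5) | CC(C)[Si](OC1=CC2=C(COC2=O)C(=O)C1CC=C)(C(C)C)C(C)C | intermediate
8 | 5-allyl-4-hydroxy-6-[(triisopropylsilyl)oxy]phthalide | CC(C)[Si](Oc1cc2C(=O)OCc2c(O)c1CC=C)(C(C)C)C(C)C | intermediate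
9 | 5-allyl-6-[(triisopropylsilyl)oxy]-4-(vinyloxy)phthalide | CC(C)[Si](Oc1cc2C(=O)OCc2c(OC=C)c1CC=C)(C(C)C)C(C)C | intermediate
10 | lactone of 8-(hydroxymethyl)-5-[(triisopropylsilyl)oxy]-4H-chromene-7-carboxylic acid | CC(C)[Si](Oc1cc2C(=O)OCc2c2OC=CCc12)(C(C)C)C(C)C | intermediate
11 | cyclic hemiacetal (lactol) of 8-(hydroxymethyl)-5-[(triisopropylsilyl)oxy]-4H-chromene-7-carbaldehyde | CC(C)[Si](Oc1cc2C(O)OCc2c2OC=CCc12)(C(C)C)C(C)C | intermediate
12 | {7-(1,3-diphenylimidazolidin-2-yl)-5-[(triisopropylsilyl)oxy]-4H-chromen-8-yl}methanol | CC(C)[Si](Oc1cc(C2N(c3ccccc3)CCN2c2ccccc2)c(CO)c2OC=CCc12)(C(C)C)C(C)C | intermediate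
13 | (S)-3-hydroxydihydrofuran-2(3H)-one | O[C@H]1CCOC1=O | starting material
14 | (3S)-4-methylpentane-1,3,4-triol | OCC[C@H](O)C(C)(C)O | intermediate
15 | 2-[(4S)-2,2,5,5-tetramethyl-1,3-dioxolan-4-yl]ethan-1-ol | OCC[C@@H]1OC(C)(C)OC1(C)C | intermediate
16 | (4S)-4-(2-iodoethyl)-2,2,5,5-tetramethyl-1,3-dioxolane | ICC[C@@H]1OC(C)(C)OC1(C)C | intermediate
17 | 2,3-dihydrofuran | C1=COCC1 | starting material
18 | {2-[(4S)-2,2,5,5-tetramethyl-1,3-dioxolan-4-yl]ethyl}lithium | [Li]CC[C@@H]1OC(C)(C)OC1(C)C | intermediate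
19 | 5-lithio-2,3-dihydrofuran | [Li]C1=CCCO1 | intermediate
20 | lithium alkyl(4,5-dihydrofuran-2-yl)cuprate from 18 and 19 | [Li+].C1(=CCCO1)[Cu-]CC[C@@H]1OC(C)(C)OC1(C)C | intermediate
21 | ring-opened alkenylcopper lithium alkoxide (copper cis to the CH2CH2OLi arm) | [Li]OCC/C=C(\[Cu])CC[C@@H]1OC(C)(C)OC1(C)C | intermediate
22 | (3E)-4-methyl-6-[(4S)-2,2,5,5-tetramethyl-1,3-dioxolan-4-yl]hex-3-en-1-ol | OCC/C=C(\C)CC[C@@H]1OC(C)(C)OC1(C)C | intermediate
23 | (4S)-4-[(3E)-6-iodo-3-methylhex-3-en-1-yl]-2,2,5,5-tetramethyl-1,3-dioxolane | ICC/C=C(\C)CC[C@@H]1OC(C)(C)OC1(C)C | intermediate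
24 | homoallyllithium from 23 | [Li]CC/C=C(\C)CC[C@@H]1OC(C)(C)OC1(C)C | intermediate
25 | dilithiated 12 (lithium alkoxide and C2-lithiated 4H-chromene) | CC(C)[Si](Oc1cc(C2N(c3ccccc3)CCN2c2ccccc2)c(CO[Li])c2OC([Li])=CCc12)(C(C)C)C(C)C | intermediate
26 | lithium alkyl(4H-chromen-2-yl)cuprate from 24 and 25 | [Li+].CC(C)[Si](Oc1cc(C2N(c3ccccc3)CCN2c2ccccc2)c(CO[Li])c2OC(=CCc12)[Cu-]CC/C=C(\C)CC[C@@H]1OC(C)(C)OC1(C)C)(C(C)C)C(C)C | intermediate
27 | ring-opened alkenylcopper lithium aryloxide (copper on C3', cis to the benzylic CH2) | CC(C)[Si](Oc1cc(C2N(c3ccccc3)CCN2c2ccccc2)c(CO[Li])c(O[Li])c1C/C=C(\[Cu])CC/C=C(\C)CC[C@@H]1OC(C)(C)OC1(C)C)(C(C)C)C(C)C | intermediate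
28 | [2-(1,3-diphenylimidazolidin-2-yl)-6-hydroxy-5-{(2E,6E)-3,7-dimethyl-9-[(4S)-2,2,5,5-tetramethyl-1,3-dioxolan-4-yl]nona-2,6-dien-1-yl}-4-[(triisopropylsilyl)oxy]phenyl]methanol | CC(C)[Si](Oc1cc(C2N(c3ccccc3)CCN2c2ccccc2)c(CO)c(O)c1C/C=C(\C)CC/C=C(\C)CC[C@@H]1OC(C)(C)OC1(C)C)(C(C)C)C(C)C | intermediate
29 | 5-[(2E,6E,10S)-10,11-dihydroxy-3,7,11-trimethyldodeca-2,6-dien-1-yl]-6-[(triisopropylsilyl)oxy]-1,3-dihydroisobenzofuran-1,4-diol | C/C(=C\Cc1c(O[Si](C(C)C)(C(C)C)C(C)C)cc2c(c1O)COC2O)CC/C=C(\C)CC[C@H](O)C(C)(C)O | intermediate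
30 | 4-hydroxy-5-[(2E,6E,10S)-10,11-dihydroxy-3,7,11-trimethyldodeca-2,6-dien-1-yl]-6-[(triisopropylsilyl)oxy]isobenzofuran-1(3H)-one | C/C(=C\Cc1c(O[Si](C(C)C)(C(C)C)C(C)C)cc2c(c1O)COC2=O)CC/C=C(\C)CC[C@H](O)C(C)(C)O | intermediate
31 | 4,6-dihydroxy-5-[(2E,6E,10S)-10,11-dihydroxy-3,7,11-trimethyldodeca-2,6-dien-1-yl]isobenzofuran-1(3H)-one | C/C(=C\Cc1c(O)cc2c(c1O)COC2=O)CC/C=C(\C)CC[C@H](O)C(C)(C)O | target

**Count and risks**

Total step count: 18. Longest linear sequence: 13 steps (steps 1–9 and 15–18, from 1 to 31).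

Steps most likely to fail:

1. Step 15. The base may remove a benzylic-allylic proton at C4 of the chromene instead of the vinylic C2 proton. The lithiated aryl enol ether may lose lithium aryloxide before the 1,2-shift. The phenoxide or alkoxide may be methylated in competition with the alkenylcopper. The fallback sets out from 10 and 23 and comes back at 28, using only known reaction types and no lithiated enol ether. Addition of benzenesulfinic acid across the enol ether of 10 (CH2Cl2, rt) should give the 2-(phenylsulfonyl)chroman lactone F1. DIBAL-H reduction as in step 8 gives the lactol F2, and condensation with N,N'-diphenylethane-1,2-diamine as in step 9 gives the aminal alcohol F3. Treatment of F3 with n-BuLi (2.1 equiv, THF, −78 °C) removes the hydroxyl proton and then the proton on the carbon between oxygen and sulfone, by far the most acidic C–H. Alkylation with iodide 23 gives the tertiary sulfone F4. On warming with i-Pr2NEt, F4 loses benzenesulfinate to give the 2-alkyl-4H-chromene F5. Kumada-type coupling of F5 with MeMgBr and NiCl2(PPh3)2 (toluene, 80 °C) replaces the ring C–O bond by C–CH3 with retention, which places the methyl cis to the benzylic CH2 and gives 28.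

2. Step 3. Silylation may occur at the wrong phenol or at both, because the steric difference between the two hydroxyl groups is modest. The fallback sets out from 1 and comes back at 5, and fixes the position of the silyl ether by construction. BBr3 demethylation of 1 gives 3,5-dihydroxybenzoic acid F6, and Fischer esterification gives methyl 3,5-dihydroxybenzoate F7. Monosilylation with TIPSCl, where the two phenols are equivalent so that only mono/bis selection matters and diol and bis-ether can be recycled, gives methyl 3-hydroxy-5-[(triisopropylsilyl)oxy]benzoate F8. Ortho-formylation with MgCl2, Et3N and paraformaldehyde occurs only ortho to the free phenol and is kept from the site beside the silyl ether by its bulk, giving methyl 2-formyl-3-hydroxy-5-[(triisopropylsilyl)oxy]benzoate F9. NaBH4 reduction gives the hydroxymethyl ester F10, which lactonises to 5.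

3. Step 7. Ruthenium hydride species may move the allyl double bond into conjugation, which leads to a benzofuran on ring closure, or the catalyst may be arrested as a Fischer carbene at the vinyl ether. The fallback sets out from 8 and comes back at 10 without metathesis. Hydroboration of the allyl group with 9-BBN and oxidation with H2O2/NaOAc gives 4-hydroxy-5-(3-hydroxypropyl)-6-[(triisopropylsilyl)oxy]phthalide F11. Parikh–Doering oxidation of the primary alcohol gives the aldehyde in its ring-closed form, the 2-hydroxychroman lactol F12. Dehydration through the mesylate (MsCl, Et3N, CH2Cl2, 0 °C to rt) gives the 4H-chromene 10.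

Further compounds
F1 | step 15 | lactone of 8-(hydroxymethyl)-2-(phenylsulfonyl)-5-[(triisopropylsilyl)oxy]chromane-7-carboxylic acid | CC(C)[Si](Oc1cc2C(=O)OCc2c2OC(CCc12)S(=O)(=O)c1ccccc1)(C(C)C)C(C)C
F2 | step 15 | lactol from F1 | CC(C)[Si](Oc1cc2C(O)OCc2c2OC(CCc12)S(=O)(=O)c1ccccc1)(C(C)C)C(C)C
F3 | step 15 | {7-(1,3-diphenylimidazolidin-2-yl)-2-(phenylsulfonyl)-5-[(triisopropylsilyl)oxy]chroman-8-yl}methanol | CC(C)[Si](Oc1cc(C2N(c3ccccc3)CCN2c2ccccc2)c(CO)c2OC(CCc12)S(=O)(=O)c1ccccc1)(C(C)C)C(C)C
F4 | step 15 | C2-alkylated sulfone from F3 and 23 | CC(C)[Si](Oc1cc(C2N(c3ccccc3)CCN2c2ccccc2)c(CO)c2OC(CCc12)(CC/C=C(\C)CC[C@@H]1OC(C)(C)OC1(C)C)S(=O)(=O)c1ccccc1)(C(C)C)C(C)C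
F5 | step 15 | {7-(1,3-diphenylimidazolidin-2-yl)-2-{(3E)-4-methyl-6-[(4S)-2,2,5,5-tetramethyl-1,3-dioxolan-4-yl]hex-3-en-1-yl}-5-[(triisopropylsilyl)oxy]-4H-chromen-8-yl}methanol | CC(C)[Si](Oc1cc(C2N(c3ccccc3)CCN2c2ccccc2)c(CO)c2OC(CC/C=C(\C)CC[C@@H]3OC(C)(C)OC3(C)C)=CCc12)(C(C)C)C(C)C
F6 | step 3 | 3,5-dihydroxybenzoic acid | OC(=O)c1cc(O)cc(O)c1
F7 | step 3 | methyl 3,5-dihydroxybenzoate | COC(=O)c1cc(O)cc(O)c1
F8 | step 3 | methyl 3-hydroxy-5-[(triisopropylsilyl)oxy]benzoate | COC(=O)c1cc(O)cc(O[Si](C(C)C)(C(C)C)C(C)C)c1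
F9 | step 3 | methyl 2-formyl-3-hydroxy-5-[(triisopropylsilyl)oxy]benzoate | COC(=O)c1cc(O[Si](C(C)C)(C(C)C)C(C)C)cc(O)c1C=O
F10 | step 3 | methyl 3-hydroxy-2-(hydroxymethyl)-5-[(triisopropylsilyl)oxy]benzoate | COC(=O)c1cc(O[Si](C(C)C)(C(C)C)C(C)C)cc(O)c1CO
F11 | step 7 | 4-hydroxy-5-(3-hydroxypropyl)-6-[(triisopropylsilyl)oxy]phthalide | CC(C)[Si](Oc1cc2C(=O)OCc2c(O)c1CCCO)(C(C)C)C(C)C
F12 | step 7 | lactone of 2-hydroxy-8-(hydroxymethyl)-5-[(triisopropylsilyl)oxy]chromane-7-carboxylic acid | CC(C)[Si](Oc1cc2C(=O)OCc2c2OC(O)CCc12)(C(C)C)C(C)C
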